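Ring B is hexasubstituted (C1 CO2CH3, C2 OH, C3 CH3, C4 O-acyl, C5 Cl, C6 CH3) and its C4 oxygen carries the di-ortho-substituted ring A acyl group. Everything rests on cutting ring B at C1–C2 and C5–C6: a [4+2] cycloaddition of a four-carbon diene (C2–C5) with methyl but-2-ynoate (C1, C6), followed by loss of methanol, assembles the complete arene with the depside ester already in place. The diene is a silyl ketene acetal at C2 that bears the benzyl-protected ring A aroyloxy group at C4 and chlorine at C5; it comes from O-acylation of a small chloro keto ester. Debenzylation and formylation at ring A C5' finish the synthesis.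

Key step: step 7

Remark on the chemistry: ring A is numbered C1' (C=O), C2' (CH3), C3' (Cl), C4' (OH), C5' (CHO), C6' (OH), so the carbon formylated at the end is C5' (C3' carries chlorine); the alkene geometries drawn for 10, 11 and 12 are the expected ones and none of them survives in the arene.

Step 1
Reactants: 1 methyl 2,4-dihydroxy-6-methylbenzoate (methyl orsellinate)
Product: 2 methyl 3-chloro-4,6-dihydroxy-2-methylbenzoate
Conditions: SO2Cl2 (1.05 equiv), Et2O, 0 °C to rt
Reagents that add atoms: sulfuryl chloride, O=S(=O)(Cl)Cl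
Why: Electrophilic aromatic chlorination, which on this resorcinol ring should go to the carbon flanked by CH3 and the free OH (para to the ester-chelated OH) and not to the crowded carbon between the two hydroxyls, one equivalent of reagent limiting dichlorination.

Step 2
Reactants: 2 methyl 3-chloro-4,6-dihydroxy-2-methylbenzoate
Product: 3 methyl 4,6-bis(benzyloxy)-3-chloro-2-methylbenzoate
Conditions: BnBr (2.5 equiv), K2CO3 (3 equiv), DMF, 60 °C
Reagents that add atoms: benzyl bromide, BrCc1ccccc1
Why: Williamson ether synthesis, with DMF and gentle heating so that the hydrogen-bonded hydroxyl next to the ester is alkylated as well.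

Step 3
Reactants: 3 methyl 4,6-bis(benzyloxy)-3-chloro-2-methylbenzoate
Product: 4 4,6-bis(benzyloxy)-3-chloro-2-methylbenzoic acid
Conditions: KOH (10 equiv), DMSO/H2O, 90 °C; then aq HCl
Reagents that add atoms: potassium hydroxide, [K+].[OH-]
Why: Saponification of a di-ortho-substituted benzoate needs forcing hydroxide conditions, to which the benzyl ethers and the unactivated aryl chloride are inert.

Step 4
Reactants: 5 methyl propanoate; 6 chloroacetyl chloride
Product: 8 methyl 4-chloro-2-methyl-3-oxobutanoate (racemic), via lithium enolate of methyl propanoate 7 (not isolated)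
Conditions: LiN(iPr)2 (2.1 equiv), 5 (2.1 equiv), THF, −78 °C; then 6 (1.0 equiv), −78 °C; aq NH4Cl
Reagents that add atoms: none
Why: Crossed Claisen-type C-acylation of the preformed ester enolate by the acid chloride, the second equivalent of enolate taking the acidic proton of the product so that it is not acylated twice; the C2 stereocentre forms as a racemate and becomes sp2 in step 5.

Step 5
Reactants: 4 4,6-bis(benzyloxy)-3-chloro-2-methylbenzoic acid; 8 methyl 4-chloro-2-methyl-3-oxobutanoate
Product: 10 methyl (2E)-3-{[4,6-bis(benzyloxy)-3-chloro-2-methylbenzoyl]oxy}-4-chloro-2-methylbut-2-enoate, via 4,6-bis(benzyloxy)-3-chloro-2-methylbenzoyl chloride 9 (not isolated)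
Conditions: (COCl)2 (1.5 equiv), DMF (cat.), CH2Cl2, 0 °C to rt; concentrate; then 8 (1.2 equiv), iPr2NEt (1.5 equiv), DMAP (0.05 equiv), CH2Cl2, 0 °C to rt
Reagents that add atoms: none
Why: Acid chloride formation followed by amine-mediated O-acylation of the keto ester enolate, in which the hard, hindered aroyl chloride should take the enolate oxygen and not the fully substituted alpha carbon; the (E)-isomer is expected with a non-chelating base, and either isomer gives the same diene.

Step 6
Reactants: 10 methyl (2E)-3-{[4,6-bis(benzyloxy)-3-chloro-2-methylbenzoyl]oxy}-4-chloro-2-methylbut-2-enoate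
Product: 12 (1Z,3Z)-1-chloro-4-methoxy-3-methyl-4-[(trimethylsilyl)oxy]buta-1,3-dien-2-yl 4,6-bis(benzyloxy)-3-chloro-2-methylbenzoate, via lithium dienolate 11 (not isolated)
Conditions: Me3SiCl (2 equiv), then LiN(iPr)2 (1.15 equiv) added slowly, THF, −78 °C to 0 °C; evaporate, pentane, filter under Ar; used crude
Reagents that add atoms: chlorotrimethylsilane, C[Si](C)(C)Cl
Why: Gamma-deprotonation of a beta-oxygenated enoate and O-silylation of the extended ester enolate is the standard entry to 1-alkoxy-1-silyloxy dienes; the CH2Cl protons are the most acidic in 10, and having Me3SiCl present during base addition keeps the lifetime of dienolate 11 short.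

Step 7
Reactants: 12 (1Z,3Z)-1-chloro-4-methoxy-3-methyl-4-[(trimethylsilyl)oxy]buta-1,3-dien-2-yl 4,6-bis(benzyloxy)-3-chloro-2-methylbenzoate; 13 methyl but-2-ynoate
Product: 16 methyl 4-{[4,6-bis(benzyloxy)-3-chloro-2-methylbenzoyl]oxy}-3-chloro-6-hydroxy-2,5-dimethylbenzoate, via cyclohexa-1,4-diene cycloadduct 14 (not isolated), via aryl trimethylsilyl ether 15 (not isolated)
Conditions: 13 (5 equiv), 2,6-di-tert-butylpyridine (0.1 equiv), PhMe, 115 °C, sealed tube, Ar; then 1 M HCl, THF, rt
Reagents that add atoms: none
Why: Proposed new method: diene 12 in its s-cis conformation should add to ynoate 13 in a thermal, strongly asynchronous [4+2] cycloaddition (in the limit a vinylogous Mukaiyama–Michael addition followed by ring closure) that forms C5–C6 and C1–C2; the closest known reaction type is the Diels–Alder reaction of 1,1,3-trioxygenated ketene-acetal dienes with acetylenic esters followed by aromatization, not yet shown with an acyloxy group at the 3-position and a chlorine on the diene terminus. Ring B is closed by intermolecular [4+2] annulation, four ring carbons coming from 12 and two from 13. Regioselectivity is the one selectivity needed, and it is secured by the ketene-acetal oxygens and the 3-acyloxy group, which together make the chlorine-bearing terminus the nucleophilic end, so it bonds to the methyl-bearing beta carbon of 13 while the acetal carbon bonds to the ester-bearing alpha carbon. Cycloadduct 14 has two transient sp3 centres (the C2 ketal and C5 with H and Cl) whose relative configuration is irrelevant, because the more basic methoxy group ionizes from C2 and the doubly allylic C5 proton is then lost, a formal 1,4-elimination of methanol that gives arene 15. Chlorine cannot be eliminated because C2 bears no hydrogen, and dilute acid finally hydrolyses the aryl silyl ether to 16, which has no stereocentre.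

Step 8
Reactants: 16 methyl 4-{[4,6-bis(benzyloxy)-3-chloro-2-methylbenzoyl]oxy}-3-chloro-6-hydroxy-2,5-dimethylbenzoate
Product: 17 methyl 3-chloro-4-[(3-chloro-4,6-dihydroxy-2-methylbenzoyl)oxy]-6-hydroxy-2,5-dimethylbenzoate
Conditions: BCl3 (5 equiv), pentamethylbenzene (6 equiv), CH2Cl2, −78 °C; then H2O
Reagents that add atoms: none
Why: Lewis-acid cleavage of aryl benzyl ethers by BCl3 at low temperature with pentamethylbenzene as a non-basic trap for the benzyl cation (Friedel–Crafts capture), conditions under which the depside ester, the salicylate methyl ester and both aryl chlorides should be inert.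

Step 9
Reactants: 17 methyl 3-chloro-4-[(3-chloro-4,6-dihydroxy-2-methylbenzoyl)oxy]-6-hydroxy-2,5-dimethylbenzoate
Product: 19 methyl 3-chloro-4-[(3-chloro-5-formyl-4,6-dihydroxy-2-methylbenzoyl)oxy]-6-hydroxy-2,5-dimethylbenzoate (target CNP0249536.0), via chloro(methoxy)methyl arene 18 (not isolated)
Conditions: Cl2CHOCH3 (3 equiv), TiCl4 (5 equiv), CH2Cl2, 0 °C to rt; then 1 M HCl, rt
Reagents that add atoms: dichloromethyl methyl ether, COC(Cl)Cl; water, O
Why: Rieche formylation (Friedel–Crafts attack on the chloro(methoxy)carbenium ion from Cl2CHOCH3 and TiCl4) at ring A C5', the only aromatic C–H of 17 and ortho to two titanium-bound phenoxides, ring B being fully substituted; aqueous acid then hydrolyses the alpha-chloro ether 18 to the aldehyde.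

Compound list
1 | methyl 2,4-dihydroxy-6-methylbenzoate (methyl orsellinate) | COC(=O)c1c(C)cc(O)cc1O | starting material
2 | methyl 3-chloro-4,6-dihydroxy-2-methylbenzoate | COC(=O)c1c(C)c(Cl)c(O)cc1O | intermediate
3 | methyl 4,6-bis(benzyloxy)-3-chloro-2-methylbenzoate | COC(=O)c1c(C)c(Cl)c(OCc2ccccc2)cc1OCc1ccccc1 | intermediate
4 | 4,6-bis(benzyloxy)-3-chloro-2-methylbenzoic acid | OC(=O)c1c(C)c(Cl)c(OCc2ccccc2)cc1OCc1ccccc1 | intermediate
5 | methyl propanoate | CCC(=O)OC | starting material
6 | chloroacetyl chloride | ClCC(Cl)=O | starting material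
7 | lithium 1-methoxyprop-1-en-1-olate (lithium enolate of methyl propanoate, CH3 trans to OLi) | C/C=C(/O[Li])OC | intermediate (not isolated)
8 | methyl 4-chloro-2-methyl-3-oxobutanoate (racemic) | COC(=O)C(C)C(=O)CCl | intermediate
9 | 4,6-bis(benzyloxy)-3-chloro-2-methylbenzoyl chloride | O=C(Cl)c1c(C)c(Cl)c(OCc2ccccc2)cc1OCc1ccccc1 | intermediate (not isolated)
10 | methyl (2E)-3-{[4,6-bis(benzyloxy)-3-chloro-2-methylbenzoyl]oxy}-4-chloro-2-methylbut-2-enoate | COC(=O)/C(C)=C(\CCl)OC(=O)c1c(C)c(Cl)c(OCc2ccccc2)cc1OCc1ccccc1 | intermediate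
11 | lithium 3-{[4,6-bis(benzyloxy)-3-chloro-2-methylbenzoyl]oxy}-4-chloro-1-methoxy-2-methylbuta-1,3-dien-1-olate (OLi cis to C3, Cl cis to the aroyloxy group) | [Li]O/C(OC)=C(C)\C(OC(=O)c1c(C)c(Cl)c(OCc2ccccc2)cc1OCc1ccccc1)=C\Cl | intermediate (not isolated)
12 | (1Z,3Z)-1-chloro-4-methoxy-3-methyl-4-[(trimethylsilyl)oxy]buta-1,3-dien-2-yl 4,6-bis(benzyloxy)-3-chloro-2-methylbenzoate | C[Si](C)(C)O/C(OC)=C(C)\C(OC(=O)c1c(C)c(Cl)c(OCc2ccccc2)cc1OCc1ccccc1)=C\Cl | intermediate (key-step precursor)
13 | methyl but-2-ynoate | CC#CC(=O)OC | starting material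
14 | methyl 4-{[4,6-bis(benzyloxy)-3-chloro-2-methylbenzoyl]oxy}-3-chloro-6-methoxy-2,5-dimethyl-6-[(trimethylsilyl)oxy]cyclohexa-1,4-diene-1-carboxylate (racemic, OCH3 cis to Cl) | COC(=O)C1=C(C)[C@@H](Cl)C(OC(=O)c2c(C)c(Cl)c(OCc3ccccc3)cc2OCc2ccccc2)=C(C)[C@]1(OC)O[Si](C)(C)C | intermediate (not isolated)
15 | methyl 4-{[4,6-bis(benzyloxy)-3-chloro-2-methylbenzoyl]oxy}-3-chloro-2,5-dimethyl-6-[(trimethylsilyl)oxy]benzoate | COC(=O)c1c(C)c(Cl)c(OC(=O)c2c(C)c(Cl)c(OCc3ccccc3)cc2OCc2ccccc2)c(C)c1O[Si](C)(C)C | intermediate (not isolated)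
16 | methyl 4-{[4,6-bis(benzyloxy)-3-chloro-2-methylbenzoyl]oxy}-3-chloro-6-hydroxy-2,5-dimethylbenzoate | COC(=O)c1c(C)c(Cl)c(OC(=O)c2c(C)c(Cl)c(OCc3ccccc3)cc2OCc2ccccc2)c(C)c1O | intermediate (key-step product)
17 | methyl 3-chloro-4-[(3-chloro-4,6-dihydroxy-2-methylbenzoyl)oxy]-6-hydroxy-2,5-dimethylbenzoate | COC(=O)c1c(C)c(Cl)c(OC(=O)c2c(C)c(Cl)c(O)cc2O)c(C)c1O | intermediate
18 | methyl 3-chloro-4-({3-chloro-5-[chloro(methoxy)methyl]-4,6-dihydroxy-2-methylbenzoyl}oxy)-6-hydroxy-2,5-dimethylbenzoate (racemic at the new CH) | COC(=O)c1c(C)c(Cl)c(OC(=O)c2c(C)c(Cl)c(O)c(C(Cl)OC)c2O)c(C)c1O | intermediate (not isolated)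
19 | methyl 3-chloro-4-[(3-chloro-5-formyl-4,6-dihydroxy-2-methylbenzoyl)oxy]-6-hydroxy-2,5-dimethylbenzoate | COC(=O)c1c(C)c(Cl)c(OC(=O)c2c(C)c(Cl)c(O)c(C=O)c2O)c(C)c1O | target

Total step count: 9. Longest linear sequence: 8 steps (steps 1, 2, 3, 5, 6, 7, 8, 9 from compound 1; step 4 is a one-step branch).

Steps most likely to fail

Step 7 (proposed new method). The acyloxy and chloro groups lower the nucleophilicity of the diene and the ynoate is a slow dienophile, so protodesilylation back to the enoate, thermal silyl or acyl migration, or oligomerization may outrun cycloaddition. Loss of silanol in place of methanol would leave the C2 oxygen methylated. The fallback uses known chemistry, sets out from acid 4 and comes back at 16. Purchased methyl 2,4-dihydroxy-3,6-dimethylbenzoate (COC(=O)c1c(C)cc(O)c(C)c1O) is chlorinated with SO2Cl2 in Et2O at its only free ring carbon to give methyl 3-chloro-4,6-dihydroxy-2,5-dimethylbenzoate F1. Acid 4 and F1 are then condensed with (CF3CO)2O in toluene, the classical depside esterification through the mixed anhydride and acylium ion, which acylates the non-chelated C4 hydroxyl and should give 16 directly. Steps 8 and 9 follow unchanged.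

Step 6. Deprotonation of the ring A benzylic methyl ortho to the ester, acyl transfer within the dienolate, C-silylation, or hydrolysis of the silyl ketene acetal during isolation may prevent clean formation of the diene. The fallback sets out from acid 4 and comes back at target 19; it avoids both the diene and the doubly hindered esterification by adding the ring B chlorine last. Acid 4 is condensed with purchased methyl 2,4-dihydroxy-3,6-dimethylbenzoate ((CF3CO)2O, toluene) at its free C4 hydroxyl to give methyl 4-{[4,6-bis(benzyloxy)-3-chloro-2-methylbenzoyl]oxy}-2-hydroxy-3,6-dimethylbenzoate F2. BCl3 and pentamethylbenzene at −78 °C remove the benzyl groups to give methyl 4-[(3-chloro-4,6-dihydroxy-2-methylbenzoyl)oxy]-2-hydroxy-3,6-dimethylbenzoate F3. Rieche formylation (Cl2CHOCH3, TiCl4) ortho to the two ring A hydroxyls gives methyl 4-[(3-chloro-5-formyl-4,6-dihydroxy-2-methylbenzoyl)oxy]-2-hydroxy-3,6-dimethylbenzoate F4. SO2Cl2 then chlorinates the single remaining aromatic C–H, ring B C5, to give 19.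

Step 9. Titanium chelation by three phenols and two ester carbonyls may leave the doubly flanked, chlorine- and ester-deactivated C5' unreactive, and prolonged exposure to the Lewis acid may cleave the depside ester. The fallback sets out from 17 and comes back at 19. It is a Duff formylation with hexamethylenetetramine in CF3CO2H at 80 °C followed by aqueous acid, which uses an iminium electrophile in a protic acid with no metal chelation and passes through aminomethylation, hydride transfer and hydrolysis. It creates no compound outside the list (entry F0).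

Further compounds
F1 | step 7 | methyl 3-chloro-4,6-dihydroxy-2,5-dimethylbenzoate | COC(=O)c1c(C)c(Cl)c(O)c(C)c1O
F2 | step 6 | methyl 4-{[4,6-bis(benzyloxy)-3-chloro-2-methylbenzoyl]oxy}-2-hydroxy-3,6-dimethylbenzoate | COC(=O)c1c(C)cc(OC(=O)c2c(C)c(Cl)c(OCc3ccccc3)cc2OCc2ccccc2)c(C)c1O
F3 | step 6 | methyl 4-[(3-chloro-4,6-dihydroxy-2-methylbenzoyl)oxy]-2-hydroxy-3,6-dimethylbenzoate | COC(=O)c1c(C)cc(OC(=O)c2c(C)c(Cl)c(O)cc2O)c(C)c1O
F4 | step 6 | methyl 4-[(3-chloro-5-formyl-4,6-dihydroxy-2-methylbenzoyl)oxy]-2-hydroxy-3,6-dimethylbenzoate | COC(=O)c1c(C)cc(OC(=O)c2c(C)c(Cl)c(O)c(C=O)c2O)c(C)c1O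
F0 | step 9 | none | none
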